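**Retrosynthetic overview**

1. Target = 5,7-dihydroxy-2-(5-hydroxy-2,4-dimethoxyphenyl)-3,6,8-trimethoxychromen-4-one. Ring C (the pyranone) is the only ring made and is closed last, by hydrogenolysis and cyclodehydration of a tetrabenzylated 2-methoxy-1,3-diketone. Ring A is symmetric, so either ortho hydroxyl gives the same flavone.
2. 2-Methoxy-1,3-diketone ⇒ ring A aryl iodide + CO + ring B α-methoxy ketone (proposed carbonylative α-arylation; it makes the C4–C4a and C3–C4 bonds in one step).
3. Ring A iodide ⇒ 2,6-dimethoxyphenol: O-benzylation, double bromination, double C–O hydroxylation, benzylation, iodination of the last C–H.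
4. Ring B ketone ⇒ 5-bromo-2,4-dimethoxybenzaldehyde: Dakin-type oxidation (CHO to OH), benzylation, Br–Li exchange and Weinreb acylation.
5. Order of rings: rings A and B are bought as benzenes and dressed separately; ring C is formed in the final step.

Assumption: the target has no stereocentre, axis or stereogenic double bond, so it is achiral and no enantiocontrol is needed; 2,6-dimethoxyphenol, 5-bromo-2,4-dimethoxybenzaldehyde and N,2-dimethoxy-N-methylacetamide are taken as commercial.

**Route**

Step 1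
Reactants: 1 2,6-dimethoxyphenol
Product: 2 2-(benzyloxy)-1,3-dimethoxybenzene
Conditions: BnBr (1.2 equiv), K2CO3 (1.5 equiv), DMF, 60 °C
Reagents that add atoms: benzyl bromide, BrCc1ccccc1
Why: Williamson ether synthesis on the phenoxide; it protects the future 7-OH and replaces the para-directing free phenol by a twisted, weakly donating ether.

Step 2
Reactants: 2 2-(benzyloxy)-1,3-dimethoxybenzene
Product: 3 3-(benzyloxy)-1,5-dibromo-2,4-dimethoxybenzene
Conditions: NBS (2.1 equiv), MeCN, 0 °C to rt, dark
Reagents that add atoms: N-bromosuccinimide, BrN1C(=O)CCC1=O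
Why: Electrophilic aromatic bromination; each brominated carbon is ortho to one methoxy group and para to the other, whereas the remaining carbon is only para to the out-of-plane central benzyloxy group, so the two bromines flank the C–H that later becomes C4a.

Step 3
Reactants: 3 3-(benzyloxy)-1,5-dibromo-2,4-dimethoxybenzene
Product: 4 5-(benzyloxy)-4,6-dimethoxybenzene-1,3-diol
Conditions: Pd2(dba)3 (2 mol %), tBuXPhos (8 mol %), KOH (6 equiv), degassed 1,4-dioxane–H2O (1:1), 100 °C, Ar; then 1 M HCl
Reagents that add atoms: potassium hydroxide, [K+].[OH-]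
Why: Palladium-catalysed C–O cross-coupling of aryl bromides with hydroxide (Buchwald-type hydroxylation); the bulky biaryl phosphine drives C–O reductive elimination and each bromide has only one ortho substituent.

Step 4
Reactants: 4 5-(benzyloxy)-4,6-dimethoxybenzene-1,3-diol
Product: 5 1,3,5-tris(benzyloxy)-2,4-dimethoxybenzene
Conditions: BnBr (2.4 equiv), K2CO3 (3 equiv), DMF, rt, Ar
Reagents that add atoms: benzyl bromide, BrCc1ccccc1
Why: Williamson ether synthesis; potassium phenoxides in a polar aprotic solvent alkylate on oxygen, not on the ring carbon between the two hydroxyls.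

Step 5
Reactants: 5 1,3,5-tris(benzyloxy)-2,4-dimethoxybenzene
Product: 6 1,3,5-tris(benzyloxy)-2-iodo-4,6-dimethoxybenzene
Conditions: NIS (1.1 equiv), CF3CO2H (10 mol %), MeCN, 0 °C to rt, dark
Reagents that add atoms: N-iodosuccinimide, IN1C(=O)CCC1=O
Why: Electrophilic aromatic iodination at the only ring C–H, which is activated by two ortho and one para alkoxy groups.

Step 6
Reactants: 7 5-bromo-2,4-dimethoxybenzaldehyde
Product: 9 5-bromo-2,4-dimethoxyphenol, via formate ester 8 (not isolated)
Conditions: mCPBA (1.3 equiv), CH2Cl2, 0 °C to rt; then K2CO3 (0.2 equiv), MeOH, rt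
Reagents that add atoms: mCPBA (3-chloroperoxybenzoic acid), OOC(=O)c1cccc(Cl)c1
Why: Baeyer–Villiger (Dakin-type) oxidation; the ortho and para methoxy groups favour aryl migration to the aryl formate, which base-catalysed methanolysis cleaves to the phenol.

Step 7
Reactants: 9 5-bromo-2,4-dimethoxyphenol
Product: 10 1-(benzyloxy)-5-bromo-2,4-dimethoxybenzene
Conditions: BnBr (1.2 equiv), K2CO3 (1.5 equiv), DMF, rt
Reagents that add atoms: benzyl bromide, BrCc1ccccc1
Why: Williamson ether synthesis protects the future 5'-OH as a benzyl ether that is removed with the other three at the end.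

Step 8
Reactants: 10 1-(benzyloxy)-5-bromo-2,4-dimethoxybenzene; 11 N,2-dimethoxy-N-methylacetamide
Product: 14 1-[5-(benzyloxy)-2,4-dimethoxyphenyl]-2-methoxyethan-1-one, via aryllithium 12 (not isolated), via chelated lithium adduct 13 (not isolated)
Conditions: n-BuLi (1.05 equiv), THF, −78 °C; then 11 (1.2 equiv), −78 to 0 °C; then 1 M HCl
Reagents that add atoms: none
Why: Bromine–lithium exchange (much faster at −78 °C than benzylic deprotonation) followed by Weinreb ketone synthesis; the chelated tetrahedral adduct prevents over-addition and collapses to the ketone only on acidic work-up.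

Step 9
Reactants: 6 1,3,5-tris(benzyloxy)-2-iodo-4,6-dimethoxybenzene; 14 1-[5-(benzyloxy)-2,4-dimethoxyphenyl]-2-methoxyethan-1-one
Product: 16 1-[5-(benzyloxy)-2,4-dimethoxyphenyl]-2-methoxy-3-[2,4,6-tris(benzyloxy)-3,5-dimethoxyphenyl]propane-1,3-dione, via sodium enolate 15 (not isolated)
Conditions: 14 (2.2 equiv), NaN(SiMe3)2 (2.1 equiv), THF, 0 °C; then 6 (1.0 equiv), Pd(dba)2 (5 mol %), Xantphos (6 mol %), CO (1 atm), THF–1,4-dioxane, 60 °C; then 1 M HCl (one equivalent of 14 is recovered)
Reagents that add atoms: carbon monoxide, [C-]#[O+]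
Why: Proposed new method: a three-component carbonylative α-arylation that uses an α-alkoxy ketone enolate as nucleophile and a hexasubstituted 2,6-dialkoxyaryl iodide as electrophile, neither of which has to my knowledge been shown; zerovalent palladium adds to the C–I bond of 6, the two flanking benzyloxy groups slow direct α-arylation and push the arylpalladium iodide to insert CO, the chelated sodium enolate 15 displaces iodide on the aroyl divalent palladium centre, and C–C reductive elimination (helped by the wide bite angle of Xantphos) releases 16, which the second equivalent of 15 deprotonates at once so that it cannot be acylated again or undergo retro-Claisen cleavage; the closest known reaction type is the palladium-catalysed carbonylative α-arylation of simple ketones with unhindered aryl iodides to 1,3-diketones; the new CH(OMe) centre forms as a racemate and is removed in step 10.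

Step 10
Reactants: 16 1-[5-(benzyloxy)-2,4-dimethoxyphenyl]-2-methoxy-3-[2,4,6-tris(benzyloxy)-3,5-dimethoxyphenyl]propane-1,3-dione
Product: 19 5,7-dihydroxy-2-(5-hydroxy-2,4-dimethoxyphenyl)-3,6,8-trimethoxy-4H-chromen-4-one, via tetrahydroxy diketone 17 (not isolated), via cyclic hemiketal 18 (not isolated)
Conditions: H2 (1 atm), Pd/C (10 wt % palladium on carbon), EtOAc–MeOH (1:1), rt; filter under Ar; then TsOH·H2O (20 mol %), EtOH, 70 °C
Reagents that add atoms: none
Why: Hydrogenolysis of the four benzyl ethers followed by acid-catalysed cyclodehydration of the 2-hydroxyaryl 1,3-diketone (the closing stage of a Baker–Venkataraman flavone synthesis); the two ortho hydroxyls of ring A are equivalent, only ring A carries an ortho hydroxyl, and dehydration removes all stereocentres, so a single achiral flavone results.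

**Compound list**

1 | 2,6-dimethoxyphenol | COc1cccc(OC)c1O | starting material
2 | 2-(benzyloxy)-1,3-dimethoxybenzene | COc1cccc(OC)c1OCc1ccccc1 | intermediate
3 | 3-(benzyloxy)-1,5-dibromo-2,4-dimethoxybenzene | COc1c(Br)cc(Br)c(OC)c1OCc1ccccc1 | intermediate
4 | 5-(benzyloxy)-4,6-dimethoxybenzene-1,3-diol | COc1c(O)cc(O)c(OC)c1OCc1ccccc1 | intermediate
5 | 1,3,5-tris(benzyloxy)-2,4-dimethoxybenzene | COc1c(OCc2ccccc2)cc(OCc2ccccc2)c(OC)c1OCc1ccccc1 | intermediate
6 | 1,3,5-tris(benzyloxy)-2-iodo-4,6-dimethoxybenzene | COc1c(OCc2ccccc2)c(I)c(OCc2ccccc2)c(OC)c1OCc1ccccc1 | intermediate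
7 | 5-bromo-2,4-dimethoxybenzaldehyde | COc1cc(OC)c(C=O)cc1Br | starting material
8 | 5-bromo-2,4-dimethoxyphenyl formate | COc1cc(OC)c(OC=O)cc1Br | intermediate (not isolated)
9 | 5-bromo-2,4-dimethoxyphenol | COc1cc(OC)c(O)cc1Br | intermediate
10 | 1-(benzyloxy)-5-bromo-2,4-dimethoxybenzene | COc1cc(OC)c(OCc2ccccc2)cc1Br | intermediate
11 | N,2-dimethoxy-N-methylacetamide | COCC(=O)N(C)OC | starting material
12 | [5-(benzyloxy)-2,4-dimethoxyphenyl]lithium | COc1cc(OC)c(OCc2ccccc2)cc1[Li] | intermediate (not isolated)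
13 | lithium 1-[5-(benzyloxy)-2,4-dimethoxyphenyl]-2-methoxy-1-[methoxy(methyl)amino]ethan-1-olate (racemic) | COCC([O-])(N(C)OC)c1cc(OCc2ccccc2)c(OC)cc1OC.[Li+] | intermediate (not isolated)
14 | 1-[5-(benzyloxy)-2,4-dimethoxyphenyl]-2-methoxyethan-1-one | COCC(=O)c1cc(OCc2ccccc2)c(OC)cc1OC | intermediate
15 | sodium (Z)-1-[5-(benzyloxy)-2,4-dimethoxyphenyl]-2-methoxyethen-1-olate | CO/C=C(\[O-])c1cc(OCc2ccccc2)c(OC)cc1OC.[Na+] | intermediate (not isolated)
16 | 1-[5-(benzyloxy)-2,4-dimethoxyphenyl]-2-methoxy-3-[2,4,6-tris(benzyloxy)-3,5-dimethoxyphenyl]propane-1,3-dione (racemic at C2, configurationally labile) | COc1cc(OC)c(C(=O)C(OC)C(=O)c2c(OCc3ccccc3)c(OC)c(OCc3ccccc3)c(OC)c2OCc2ccccc2)cc1OCc1ccccc1 | intermediate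
17 | 1-(5-hydroxy-2,4-dimethoxyphenyl)-2-methoxy-3-(2,4,6-trihydroxy-3,5-dimethoxyphenyl)propane-1,3-dione (racemic) | COc1cc(OC)c(C(=O)C(OC)C(=O)c2c(O)c(OC)c(O)c(OC)c2O)cc1O | intermediate (not isolated)
18 | 2,5,7-trihydroxy-2-(5-hydroxy-2,4-dimethoxyphenyl)-3,6,8-trimethoxychroman-4-one (mixture of racemic diastereomers) | COc1cc(OC)c(C2(O)Oc3c(OC)c(O)c(OC)c(O)c3C(=O)C2OC)cc1O | intermediate (not isolated)
19 | 5,7-dihydroxy-2-(5-hydroxy-2,4-dimethoxyphenyl)-3,6,8-trimethoxy-4H-chromen-4-one (achiral) | COc1cc(OC)c(-c2oc3c(OC)c(O)c(OC)c(O)c3c(=O)c2OC)cc1O | target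

**Totals and risks**

Total step count: 10. Longest linear sequence: 7 steps (steps 1, 2, 3, 4, 5, 9, 10).

The three steps most likely to fail:

Step 9 (the proposed new step). The aroyl transfer to a hindered, chelated enolate may be slow. O-acylation, hydrodeiodination, or palladation of an ortho benzyl group (direct arylation) may compete; the CO atmosphere, the absence of carboxylate base and the moderate temperature are chosen to suppress the last of these. The fallback uses known chemistry, sets out from 6 and comes back at 16. Iodine–lithium exchange on 6 (n-BuLi, THF, −78 °C) gives [2,4,6-tris(benzyloxy)-3,5-dimethoxyphenyl]lithium F1, which is carboxylated with CO2 and acidified to 2,4,6-tris(benzyloxy)-3,5-dimethoxybenzoic acid F2. (COCl)2 with catalytic DMF in CH2Cl2 converts this to 2,4,6-tris(benzyloxy)-3,5-dimethoxybenzoyl chloride F3. F3 is added at −78 °C to sodium enolate 15 (2 equiv, made from 14 as in step 9) in THF, and this crossed Claisen C-acylation gives 16.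

Step 3. The double hydroxylation of an electron-rich dibromide may stop at the mono-phenol, form diaryl ether, or give a diol that oxidises in hot aqueous base. The fallback sets out from 3 and comes back at 4, and replaces direct C–O coupling by C–B bond formation and oxidation. Double Miyaura borylation (B2pin2, Pd(dppf)Cl2, KOAc, 1,4-dioxane, 90 °C) gives 2,2'-[5-(benzyloxy)-4,6-dimethoxy-1,3-phenylene]bis(4,4,5,5-tetramethyl-1,3,2-dioxaborolane) F4. Cold oxidation (H2O2, NaOH, THF–H2O, 0 °C) then gives 4.

Step 10. Removal of four benzyl ethers, two of them hindered, may be incomplete, and the open-chain polyphenol 17 is sensitive to air and to retro-Claisen cleavage. The fallback sets out from 16 and comes back at 19, and closes ring C before the global deprotection. BCl3 (3 equiv, CH2Cl2, −78 °C) cleaves, by chelation to the ring A carbonyl, only one ortho benzyl ether and gives 3-[2,4-bis(benzyloxy)-6-hydroxy-3,5-dimethoxyphenyl]-1-[5-(benzyloxy)-2,4-dimethoxyphenyl]-2-methoxypropane-1,3-dione F5. TsOH in toluene at 80 °C closes it through 5,7-bis(benzyloxy)-2-[5-(benzyloxy)-2,4-dimethoxyphenyl]-2-hydroxy-3,6,8-trimethoxychroman-4-one F6 to 5,7-bis(benzyloxy)-2-[5-(benzyloxy)-2,4-dimethoxyphenyl]-3,6,8-trimethoxy-4H-chromen-4-one F7. This stable flavone is then debenzylated (H2, Pd/C, EtOAc–MeOH, rt) to 19.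

**Further compounds**

F1 | step 9 | [2,4,6-tris(benzyloxy)-3,5-dimethoxyphenyl]lithium | [Li]c1c(OCc2ccccc2)c(OC)c(OCc2ccccc2)c(OC)c1OCc1ccccc1
F2 | step 9 | 2,4,6-tris(benzyloxy)-3,5-dimethoxybenzoic acid | OC(=O)c1c(OCc2ccccc2)c(OC)c(OCc2ccccc2)c(OC)c1OCc1ccccc1
F3 | step 9 | 2,4,6-tris(benzyloxy)-3,5-dimethoxybenzoyl chloride | ClC(=O)c1c(OCc2ccccc2)c(OC)c(OCc2ccccc2)c(OC)c1OCc1ccccc1
F4 | step 3 | 2,2'-[5-(benzyloxy)-4,6-dimethoxy-1,3-phenylene]bis(4,4,5,5-tetramethyl-1,3,2-dioxaborolane) | COc1c(B2OC(C)(C)C(C)(C)O2)cc(B2OC(C)(C)C(C)(C)O2)c(OC)c1OCc1ccccc1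
F5 | step 10 | 3-[2,4-bis(benzyloxy)-6-hydroxy-3,5-dimethoxyphenyl]-1-[5-(benzyloxy)-2,4-dimethoxyphenyl]-2-methoxypropane-1,3-dione (racemic) | COc1cc(OC)c(C(=O)C(OC)C(=O)c2c(O)c(OC)c(OCc3ccccc3)c(OC)c2OCc2ccccc2)cc1OCc1ccccc1
F6 | step 10 | 5,7-bis(benzyloxy)-2-[5-(benzyloxy)-2,4-dimethoxyphenyl]-2-hydroxy-3,6,8-trimethoxychroman-4-one (mixture of racemic diastereomers) | COc1cc(OC)c(C2(O)Oc3c(OC)c(OCc4ccccc4)c(OC)c(OCc4ccccc4)c3C(=O)C2OC)cc1OCc1ccccc1
F7 | step 10 | 5,7-bis(benzyloxy)-2-[5-(benzyloxy)-2,4-dimethoxyphenyl]-3,6,8-trimethoxy-4H-chromen-4-one | COc1cc(OC)c(-c2oc3c(OC)c(OCc4ccccc4)c(OC)c(OCc4ccccc4)c3c(=O)c2OC)cc1OCc1ccccc1
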